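**Strategy.** The whole plan rests on opening ring C across C2–C3 and C4–C4a. The feature exploited is the C4a=C8a–O1–C2 unit shared by rings A and C: as an O-aryl oxocarbenium ion it is a cationic 2-oxadiene, and the electron-rich ring A makes C4a its nucleophilic terminus. In one operation a 2-siloxy ketene acetal (C3–C4) adds through C3 to C2 and the resulting dimethoxycarbenium ion closes onto C4a, a formal asymmetric [4+2] under chiral anion-binding catalysis that sets C2 and C3. The precursor is an open, racemic mixed acetal of 3,5-dimethoxy-2-prenylphenol and 4-silyloxybenzaldehyde that contains no pyranone ring.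

Key step: step 5

Remark: the target is read as the (2R,3R)-trans-dihydroflavonol; flavanone numbering (O1, C2, C3, C4, C4a, C5–C8, C8a) is used throughout.

Assumption: squaramide Q is the unlike diastereomer of 3-{[3,5-bis(trifluoromethyl)phenyl]amino}-4-({3,3-dimethyl-1-oxo-1-[2-(phenanthren-9-yl)pyrrolidin-1-yl]butan-2-yl}amino)cyclobut-3-ene-1,2-dione; in each reaction it is used as the enantiomer that delivers the drawn configuration.

**Step 1**
Reactants: 1 3,5-dimethoxyphenol; 2 prenyl bromide (1-bromo-3-methylbut-2-ene)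
Product: 3 3,5-dimethoxy-2-(3-methylbut-2-en-1-yl)phenol
Conditions: NaH (1.05 equiv), toluene, 0 °C; then 2 (1.0 equiv), rt
Reagents that add atoms: none
Why: Ortho-selective C-alkylation of a sodium phenoxide in a non-polar solvent, where the tight ion pair steers the allylic halide to the ortho carbon (both ortho positions of 1 are equivalent); no stereocentre is formed.

**Step 2**
Reactants: 4 4-(tert-butyldimethylsilyloxy)benzaldehyde
Product: 5 tert-butyl[4-(dimethoxymethyl)phenoxy]dimethylsilane
Conditions: HC(OMe)3, MeOH, PPTS (cat.), rt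
Reagents that add atoms: trimethyl orthoformate, COC(OC)OC
Why: Acid-catalysed acetalisation with the orthoformate as dehydrating agent; PPTS is mild enough to spare the aryl silyl ether, and no stereocentre is formed.

**Step 3**
Reactants: 5 tert-butyl[4-(dimethoxymethyl)phenoxy]dimethylsilane; 3 3,5-dimethoxy-2-(3-methylbut-2-en-1-yl)phenol
Product: 7 rac-tert-butyl(4-{[3,5-dimethoxy-2-(3-methylbut-2-en-1-yl)phenoxy](methoxy)methyl}phenoxy)dimethylsilane, via chloro ether 6 (not isolated)
Conditions: AcCl (1.0 equiv), ZnBr2 (0.1 mol %), toluene, 0 °C to rt; then 3, i-Pr2NEt, 0 °C to rt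
Reagents that add atoms: acetyl chloride, CC(=O)Cl (chlorine of 6 only)
Why: ZnBr2-catalysed acetal/acid chloride exchange gives the α-chloro ether, which O-alkylates the phenol under amine base as in a MOM-type protection; the new acetal centre is racemic and is erased in step 5.

**Step 4**
Reactants: 8 2,2-dimethoxyacetaldehyde (anhydrous, extracted and distilled from the commercial aqueous solution)
Product: 9 tert-butyl[(2,2-dimethoxyethenyl)oxy]dimethylsilane
Conditions: t-BuMe2SiOTf (1.1 equiv), Et3N (1.5 equiv), CH2Cl2, −78 to 0 °C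
Reagents that add atoms: tert-butyldimethylsilyl triflate, CC(C)(C)[Si](C)(C)OS(=O)(=O)C(F)(F)F
Why: Soft enolisation (silyl triflate/tertiary amine silyl enol ether formation) of an aldehyde whose only α-hydrogen sits on the acetal carbon, so the sole enol ether possible is the 2-siloxy ketene dimethyl acetal; no stereocentre is formed.

**Step 5**
Reactants: 7 rac-mixed aryl methyl acetal; 9 tert-butyl[(2,2-dimethoxyethenyl)oxy]dimethylsilane
Product: 13 (2R,3R)-3-(tert-butyldimethylsilyloxy)-2-[4-(tert-butyldimethylsilyloxy)phenyl]-5,7-dimethoxy-8-(3-methylbut-2-en-1-yl)-2,3-dihydro-4H-chromen-4-one, via oxocarbenium triflate 10 (not isolated), via dimethoxycarbenium triflate 11 (not isolated), via dimethyl ketal 12 (not isolated)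
Conditions: 9 (2.2 equiv, the second equivalent takes up the methanol released), squaramide Q (12 mol %, enantiomer giving (2R,3R)-13), Me3SiOTf (10 mol %), t-BuOMe, −78 °C; then 1 M HCl, THF, 0 °C
Reagents that add atoms: water, O (carbonyl oxygen of 13); trimethylsilyl triflate, C[Si](C)(C)OS(=O)(=O)C(F)(F)F (triflate counter-ion of 10 and 11 only)
Why: Proposed new method: Me3SiOTf (and then the TfOH released at each turnover) removes the methoxy group of 7 and gives the O-aryl oxocarbenium triflate 10, in which C4a=C8a–O1+=C2 is a cationic 2-oxadiene held as an ion pair by the squaramide; the CH(OSi) carbon of 9 adds to C2 (C2–C3), and because 9 carries no silyl group on its acetal oxygens the dimethoxycarbenium ion 11 cannot collapse to an ester and is captured by C4a of the trioxygenated ring A (C4–C4a), giving ketal 12 and, after hydrolysis, ketone 13. The closest known reaction types are the oxa-Povarov reaction of O-aryl oxocarbenium ions with alkenes (SnCl4-promoted, racemic), the asymmetric Povarov reaction under chiral hydrogen-bond-donor/strong-acid co-catalysis, and the enantioselective Mukaiyama-type addition of silyl ketene acetals to aromatic acetals under squaramide/silyl triflate co-catalysis. Ring C closes as a six-membered ring in a stepwise formal [4+2] (inverse-demand hetero-Diels–Alder) mode, the second bond by Friedel–Crafts attack of the endocyclic C4a=C8a bond (6-endo for the arene) on the exocyclic carbenium carbon. C2 is controlled by the catalyst, whose triflate-bound chiral pocket should leave the Si face of the (E)-oxocarbenium ion open, and C3 by the substrate, since the exo placement of the bulky siloxy group pairs the Re face of 9 with that face and gives the 2,3-trans isomer, which is also the thermodynamic one, so that a 3-epimer should drain to trans through the enol during the acidic hydrolysis without touching C2. The step needs regioselectivity (the two methoxy groups polarise 9 so that only C3 is nucleophilic, and the prenyl group at C8 leaves C4a as the only ortho carbon that can close the ring), chemoselectivity (the ketene acetal is many orders of magnitude more nucleophilic than the ortho prenyl alkene, which could otherwise trap C2) and enantiofacial control, for which the racemic acetal carbon of 7 is irrelevant because it becomes planar on ionisation.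

**Step 6**
Reactants: 13 (2R,3R)-3,4'-bis-silyl ether of the 5,7-dimethoxy-8-prenyl dihydroflavonol
Product: 14 (2R,3R)-3-(tert-butyldimethylsilyloxy)-2-[4-(tert-butyldimethylsilyloxy)phenyl]-5-hydroxy-7-methoxy-8-(3-methylbut-2-en-1-yl)-2,3-dihydro-4H-chromen-4-one
Conditions: MgI2·OEt2 (3 equiv), THF, 60 °C; dilute aq. HCl work-up
Reagents that add atoms: none
Why: Chelation-controlled demethylation in which magnesium bridges the C4 carbonyl and the peri 5-methoxy oxygen and iodide removes that methyl group by SN2, a reaction type that spares a C8 prenyl group on flavanones; the 7-methoxy group cannot chelate and the stereocentres are not involved.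

**Step 7**
Reactants: 14 (2R,3R)-5-hydroxy-7-methoxy bis-silyl ether
Product: 15 (2R,3R)-3,5-dihydroxy-2-(4-hydroxyphenyl)-7-methoxy-8-(3-methylbut-2-en-1-yl)-2,3-dihydro-4H-chromen-4-one
Conditions: HF·pyridine, pyridine, THF, 0 °C to rt
Reagents that add atoms: none
Why: Fluoride-driven desilylation (Si–F bond formation) under acidic buffering frees the 3- and 4'-hydroxyl groups without forming the 4'-phenoxide that could open ring C, so C2 and C3 should stay (2R,3R).

**Compound list**

1 | 3,5-dimethoxyphenol | COc1cc(O)cc(OC)c1 | starting material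
2 | prenyl bromide (1-bromo-3-methylbut-2-ene) | CC(C)=CCBr | starting material
3 | 3,5-dimethoxy-2-(3-methylbut-2-en-1-yl)phenol | COc1cc(OC)c(CC=C(C)C)c(O)c1 | intermediate
4 | 4-(tert-butyldimethylsilyloxy)benzaldehyde | CC(C)(C)[Si](C)(C)Oc1ccc(C=O)cc1 | starting material
5 | tert-butyl[4-(dimethoxymethyl)phenoxy]dimethylsilane | COC(OC)c1ccc(O[Si](C)(C)C(C)(C)C)cc1 | intermediate
6 | rac-tert-butyl{4-[chloro(methoxy)methyl]phenoxy}dimethylsilane | COC(Cl)c1ccc(O[Si](C)(C)C(C)(C)C)cc1 | intermediate (not isolated)
7 | rac-tert-butyl(4-{[3,5-dimethoxy-2-(3-methylbut-2-en-1-yl)phenoxy](methoxy)methyl}phenoxy)dimethylsilane | COC(Oc1cc(OC)cc(OC)c1CC=C(C)C)c1ccc(O[Si](C)(C)C(C)(C)C)cc1 | intermediate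
8 | 2,2-dimethoxyacetaldehyde | COC(OC)C=O | starting material
9 | tert-butyl[(2,2-dimethoxyethenyl)oxy]dimethylsilane | COC(OC)=CO[Si](C)(C)C(C)(C)C | intermediate
10 | (E)-[4-(tert-butyldimethylsilyloxy)benzylidene][3,5-dimethoxy-2-(3-methylbut-2-en-1-yl)phenyl]oxonium triflate | COc1cc(OC)c(CC=C(C)C)c(/[O+]=C/c2ccc(O[Si](C)(C)C(C)(C)C)cc2)c1.[O-]S(=O)(=O)C(F)(F)F | intermediate (not isolated)
11 | (2R,3R)-2-(tert-butyldimethylsilyloxy)-3-[4-(tert-butyldimethylsilyloxy)phenyl]-3-[3,5-dimethoxy-2-(3-methylbut-2-en-1-yl)phenoxy]-1,1-dimethoxypropan-1-ylium triflate | COc1cc(OC)c(CC=C(C)C)c(O[C@H](c2ccc(O[Si](C)(C)C(C)(C)C)cc2)[C@@H](O[Si](C)(C)C(C)(C)C)[C+](OC)OC)c1.[O-]S(=O)(=O)C(F)(F)F | intermediate (not isolated)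
12 | tert-butyl{4-[(2R,3R)-3-(tert-butyldimethylsilyloxy)-4,4,5,7-tetramethoxy-8-(3-methylbut-2-en-1-yl)-3,4-dihydro-2H-chromen-2-yl]phenoxy}dimethylsilane | COc1cc(OC)c2c(c1CC=C(C)C)O[C@H](c1ccc(O[Si](C)(C)C(C)(C)C)cc1)[C@@H](O[Si](C)(C)C(C)(C)C)C2(OC)OC | intermediate (not isolated)
13 | (2R,3R)-3-(tert-butyldimethylsilyloxy)-2-[4-(tert-butyldimethylsilyloxy)phenyl]-5,7-dimethoxy-8-(3-methylbut-2-en-1-yl)-2,3-dihydro-4H-chromen-4-one | COc1cc(OC)c2c(c1CC=C(C)C)O[C@H](c1ccc(O[Si](C)(C)C(C)(C)C)cc1)[C@@H](O[Si](C)(C)C(C)(C)C)C2=O | intermediate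
14 | (2R,3R)-3-(tert-butyldimethylsilyloxy)-2-[4-(tert-butyldimethylsilyloxy)phenyl]-5-hydroxy-7-methoxy-8-(3-methylbut-2-en-1-yl)-2,3-dihydro-4H-chromen-4-one | COc1cc(O)c2c(c1CC=C(C)C)O[C@H](c1ccc(O[Si](C)(C)C(C)(C)C)cc1)[C@@H](O[Si](C)(C)C(C)(C)C)C2=O | intermediate
15 | (2R,3R)-3,5-dihydroxy-2-(4-hydroxyphenyl)-7-methoxy-8-(3-methylbut-2-en-1-yl)-2,3-dihydro-4H-chromen-4-one | COc1cc(O)c2c(c1CC=C(C)C)O[C@H](c1ccc(O)cc1)[C@@H](O)C2=O | target

**Step count.** Total: 7 steps. Longest linear sequence: 5 steps (steps 2, 3, 5, 6, 7, or equally steps 1, 3, 5, 6, 7).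

**Steps most likely to fail**

1. Step 5 (proposed new method). What may go wrong:
- ionisation of 7 in the wrong direction (loss of the aryloxy group);
- acid-induced oligomerisation of 9;
- methyl transfer from 11 to triflate before ring closure, which stops the cascade at an ester;
- capture of 10 by the ortho prenyl alkene;
- weak facial discrimination by the ion pair.

Fallback, from 7 back to 13, with the two bonds made in separate, known operations. Commercial methyl 2-(tert-butyldimethylsilyloxy)acetate is converted with LiN(i-Pr)2/Me3SiCl (THF, −78 °C) into the silyl ketene acetal F1. Its enantioselective Mukaiyama-type addition to the oxocarbenium ion from 7 (squaramide Q of the handedness that delivers F2, catalytic Me3SiOTf, t-BuOMe, −78 °C; silyl transfer turns the catalyst over) should give the anti β-aryloxy methyl ester F2 and form C2–C3. Me3SnOH (1,2-dichloroethane, 70 °C) should cleave the ester to the acid F3 without β-elimination of the aryloxide. (CF3CO)2O in CH2Cl2 at 0 °C should then convert F3 through the mixed anhydride F4 into 13 by intramolecular Friedel–Crafts acylation at C4a, the only free ortho carbon. A minor 3-epimer would be corrected at the ketone stage by enolisation to the trans isomer.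

2. Step 4. What may go wrong: Mukaiyama-type self-condensation of the silyl-activated aldehyde with the enol ether already formed, and hydrolytic loss of the very electron-rich alkene on isolation.

Fallback, from 7 back to 13, in which 9 is not needed and the C3 oxygen is introduced after the annulation. Commercial 1,1-diethoxyethene replaces 9 under the conditions of step 5 (enantiomer of Q chosen for F7) and should give, through 10, the diethoxycarbenium triflate F5 and the diethyl ketal F6, and after the acidic hydrolysis the (2S)-flavanone F7. t-BuMe2SiOTf/Et3N (CH2Cl2, 0 °C) gives the silyl enol ether F8. Rubottom oxidation with dimethyldioxirane (1.0 equiv, acetone/CH2Cl2, −78 °C; the enol ether should react faster than the prenyl alkene) should epoxidise it anti to the C2 aryl group to the siloxy oxirane F9. Ring opening of F9 with 1,4-silyl shift on warming should deliver 13.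

3. Step 1. What may go wrong: O-alkylation, para C-alkylation between the two methoxy groups, and double prenylation competing with the ortho C-alkylation.

Fallback, from 1 back to 3. Pd(PPh3)4-catalysed O-alkylation of 1 with commercial tert-butyl 2-methylbut-3-en-2-yl carbonate (THF, rt; the branched ether is the kinetic product of the zerovalent-palladium allylic substitution) gives the 1,1-dimethylallyl aryl ether F10. Aromatic Claisen rearrangement (N,N-diethylaniline, 120 °C) then transfers the allyl unit with inversion to either of the two equivalent ortho carbons and gives 3 regiospecifically.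

**Further compounds**

F1 | step 5 | tert-butyl{[2-methoxy-2-(trimethylsilyloxy)ethenyl]oxy}dimethylsilane (double-bond geometry not critical) | COC(O[Si](C)(C)C)=CO[Si](C)(C)C(C)(C)C
F2 | step 5 | methyl (2R,3R)-2-(tert-butyldimethylsilyloxy)-3-[4-(tert-butyldimethylsilyloxy)phenyl]-3-[3,5-dimethoxy-2-(3-methylbut-2-en-1-yl)phenoxy]propanoate | COc1cc(OC)c(CC=C(C)C)c(O[C@H](c2ccc(O[Si](C)(C)C(C)(C)C)cc2)[C@@H](O[Si](C)(C)C(C)(C)C)C(=O)OC)c1
F3 | step 5 | (2R,3R)-2-(tert-butyldimethylsilyloxy)-3-[4-(tert-butyldimethylsilyloxy)phenyl]-3-[3,5-dimethoxy-2-(3-methylbut-2-en-1-yl)phenoxy]propanoic acid | COc1cc(OC)c(CC=C(C)C)c(O[C@H](c2ccc(O[Si](C)(C)C(C)(C)C)cc2)[C@@H](O[Si](C)(C)C(C)(C)C)C(=O)O)c1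
F4 | step 5 | mixed anhydride of F3 with trifluoroacetic acid (not isolated) | COc1cc(OC)c(CC=C(C)C)c(O[C@H](c2ccc(O[Si](C)(C)C(C)(C)C)cc2)[C@@H](O[Si](C)(C)C(C)(C)C)C(=O)OC(=O)C(F)(F)F)c1
F5 | step 4 | (3S)-3-[4-(tert-butyldimethylsilyloxy)phenyl]-3-[3,5-dimethoxy-2-(3-methylbut-2-en-1-yl)phenoxy]-1,1-diethoxypropan-1-ylium triflate (not isolated) | COc1cc(OC)c(CC=C(C)C)c(O[C@H](c2ccc(O[Si](C)(C)C(C)(C)C)cc2)C[C+](OCC)OCC)c1.[O-]S(=O)(=O)C(F)(F)F
F6 | step 4 | tert-butyl{4-[(2S)-4,4-diethoxy-5,7-dimethoxy-8-(3-methylbut-2-en-1-yl)-3,4-dihydro-2H-chromen-2-yl]phenoxy}dimethylsilane (not isolated) | COc1cc(OC)c2c(c1CC=C(C)C)O[C@H](c1ccc(O[Si](C)(C)C(C)(C)C)cc1)CC2(OCC)OCC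
F7 | step 4 | (2S)-2-[4-(tert-butyldimethylsilyloxy)phenyl]-5,7-dimethoxy-8-(3-methylbut-2-en-1-yl)-2,3-dihydro-4H-chromen-4-one | COc1cc(OC)c2c(c1CC=C(C)C)O[C@H](c1ccc(O[Si](C)(C)C(C)(C)C)cc1)CC2=O
F8 | step 4 | tert-butyl({(2S)-2-[4-(tert-butyldimethylsilyloxy)phenyl]-5,7-dimethoxy-8-(3-methylbut-2-en-1-yl)-2H-chromen-4-yl}oxy)dimethylsilane | COc1cc(OC)c2c(c1CC=C(C)C)O[C@H](c1ccc(O[Si](C)(C)C(C)(C)C)cc1)C=C2O[Si](C)(C)C(C)(C)C
F9 | step 4 | 3,4-epoxide of F8 with the oxirane oxygen anti to the C2 aryl group, (2R,3R,4R) in flavan numbering (not isolated) | COc1cc(OC)c2c(c1CC=C(C)C)O[C@H](c1ccc(O[Si](C)(C)C(C)(C)C)cc1)[C@H]1O[C@@]21O[Si](C)(C)C(C)(C)C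
F10 | step 1 | 1,3-dimethoxy-5-[(2-methylbut-3-en-2-yl)oxy]benzene | COc1cc(OC)cc(OC(C)(C)C=C)c1
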